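## Retrosynthetic overview
1. The Z-trisubstituted acrylic acid comes from an Ando Z-selective HWE of a chromene aldehyde with an α-(homoprenyl) phosphonoacetate. The E-trisubstituted alkene comes from a Johnson–Claisen rearrangement of an isopropenyl carbinol, which goes back to C2–(CH2)2–CHO.
2. The 2H-chromene C3=C4 bond comes from reduction and dehydration of a 2,2-disubstituted chroman-4-one.
3. The C2 quaternary (R) centre is set by a proposed Cu/Josiphos asymmetric conjugate addition of a functionalised Grignard reagent to a 2-methylchromone (key new step).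
4. Ring order: the aromatic ring is given, then the pyranone (chromone) ring by Fries, Claisen condensation and cyclodehydration. The stereocentre forms when C2 becomes sp3 (chromanone), and the chromene C3=C4 is unveiled next. The side chain is built last.

Assumptions:
- Grignard 8 and the Ando phosphonoacetate 17 are purchased.
- The Josiphos enantiomer named in Step 7 is assumed to give the (R) face. If (S) is obtained, switch to the pseudo-enantiomeric ligand.

## Route

**Step 1**
Reactants: 1 (4-methoxy-2-methylphenol)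
Product: 2 (4-methoxy-2-methylphenyl acetate)
Conditions: Ac2O, pyridine, cat. DMAP, CH2Cl2, 0 °C → rt
Reagents that add atoms: acetic anhydride, CC(=O)OC(C)=O
Why: O-acetylation prepares the Fries substrate.

**Step 2**
Reactants: 2
Product: 3 (1-(2-hydroxy-5-methoxy-3-methylphenyl)ethan-1-one)
Conditions: AlCl3 (2 equiv), neat, 120 °C
Reagents that add atoms: none
Why: Fries rearrangement can only place the acyl group at the single free ortho position (C6), which fixes the 8-methyl/6-oxygen pattern of the target.

**Step 3**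
Reactants: 3
Product: 4 (1-(2-hydroxy-5-methoxy-3-methylphenyl)butane-1,3-dione)
Conditions: NaH (4 equiv), EtOAc (5 equiv), THF, 65 °C
Reagents that add atoms: ethyl acetate, CCOC(C)=O (supplies the acetyl group)
Why: Claisen condensation of the ketone enolate with ethyl acetate gives the 1,3-diketone.

**Step 4**
Reactants: 4
Product: 5 (6-methoxy-2,8-dimethyl-4H-chromen-4-one)
Conditions: p-TsOH·H2O, toluene, 110 °C, Dean–Stark
Reagents that add atoms: none
Why: acid-catalysed cyclodehydration of the o-hydroxyaryl 1,3-diketone (Kostanecki/Baker–Venkataraman type) closes the pyranone.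

**Step 5**
Reactants: 5
Product: 6 (6-hydroxy-2,8-dimethyl-4H-chromen-4-one)
Conditions: BBr3 (3 equiv), CH2Cl2, −78 °C → rt
Reagents that add atoms: none
Why: the electron-poor chromone tolerates BBr3 demethylation, which would destroy the polyene at a later stage.

**Step 6**
Reactants: 6
Product: 7 (2,8-dimethyl-6-(triisopropylsilyloxy)-4H-chromen-4-one)
Conditions: TIPSCl, imidazole, DMF, rt
Reagents that add atoms: TIPSCl, Cl[Si](C(C)C)(C(C)C)C(C)C
Why: TIPS is stable to Grignard reagents, NaBH4, DIBAL, orthoester heating and LiOH, and is removed by fluoride at the end.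

**Step 7**
Reactants: 7; 8 ([2-(1,3-dioxolan-2-yl)ethyl]magnesium bromide)
Product: 9 ((R)-2-[2-(1,3-dioxolan-2-yl)ethyl]-2,8-dimethyl-6-(TIPSO)chroman-4-one)
Conditions: CuBr·SMe2 (10 mol%), (R,S)-Josiphos (tBu2P/Ph2P ferrocenyl ligand, 12 mol%), TMSCl (2 equiv), 8 (2 equiv), MTBE/CH2Cl2, −78 °C, 16 h; aq. NH4Cl work-up (TMS enol ether hydrolysed on work-up/silica)
Reagents that add atoms: none (the Grignard reagent is reactant 8)
Why: Proposed new method: the Cu–Josiphos alkyl complex (from Grignard transmetalation) binds the C2=C3 bond of the 2-methylchromone, which is a β-alkoxy enone whose C2 carries Me, OAr and C3. The chiral ligand differentiates the two enantiotopic faces of the planar C2, so alkyl transfer creates the quaternary (R) centre without needing to distinguish Me from CH2R. TMSCl activates the vinylogous ester and suppresses 1,2-addition, and the closest known reaction is Cu/Josiphos asymmetric conjugate addition of Grignard reagents to β-substituted cyclic enones and to 2-H chromones.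

**Step 8**
Reactants: 9
Product: 10 ((2R)-chroman-4-ol, C4 epimer mixture)
Conditions: NaBH4, EtOH/THF, 0 °C
Reagents that add atoms: none
Why: simple ketone reduction; the C4 epimers converge in the next step and C2 is not involved.

**Step 9**
Reactants: 10
Product: 11 ((R)-2-[2-(1,3-dioxolan-2-yl)ethyl]-2,8-dimethyl-6-(TIPSO)-2H-chromene)
Conditions: Martin sulfurane, CH2Cl2, 0 °C → rt
Reagents that add atoms: none
Why: neutral dehydration of the benzylic alcohol gives the conjugated C3=C4 alkene without touching the acid-labile C2–O bond or the acetal.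

**Step 10**
Reactants: 11
Product: 12 ((R)-3-[2,8-dimethyl-6-(TIPSO)-2H-chromen-2-yl]propanal)
Conditions: PPTS (0.2 equiv), acetone/H2O 9:1, 55 °C
Reagents that add atoms: water, O
Why: mild acetal hydrolysis (pyridinium salt, not a strong acid) avoids ionisation of the tertiary allylic aryl ether.

**Step 11**
Reactants: 12; 13 (isopropenylmagnesium bromide)
Product: 14 (5-[(2R)-2,8-dimethyl-6-(TIPSO)-2H-chromen-2-yl]-2-methylpent-1-en-3-ol, carbinol epimer mixture)
Conditions: 13 (1.5 equiv), THF, −20 → 0 °C; aq. NH4Cl
Reagents that add atoms: none (the Grignard reagent is reactant 13)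
Why: Grignard 1,2-addition to the aldehyde; the new carbinol centre is destroyed in the next step.

**Step 12**
Reactants: 14
Product: 15 (ethyl (E)-7-[(2R)-chromen-2-yl]-4-methylhept-4-enoate)
Conditions: MeC(OEt)3 (10 equiv), EtCO2H (5 mol%), 140 °C, EtOH distilled off
Reagents that add atoms: triethyl orthoacetate, CC(OCC)(OCC)OCC
Why: the Johnson–Claisen [3,3] rearrangement proceeds through a chair transition state with R equatorial, giving the E-trisubstituted alkene (about 10:1) and extending the chain by CH2CO2Et.

**Step 13**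
Reactants: 15
Product: 16 ((E)-7-[(2R)-chromen-2-yl]-4-methylhept-4-enal)
Conditions: DIBAL-H (1.1 equiv), toluene, −78 °C; Rochelle salt work-up
Reagents that add atoms: none
Why: partial ester reduction at −78 °C; the alkenes and silyl ether are inert.

**Step 14** (side branch, reagent preparation)
Reactants: 17 (ethyl bis(2-methylphenoxy)phosphorylacetate); 18 (5-bromo-2-methylpent-2-ene)
Product: 19 (ethyl 2-[bis(2-methylphenoxy)phosphoryl]-6-methylhept-5-enoate)
Conditions: NaH (1.1 equiv), THF, 0 °C; then 18, cat. NaI, 50 °C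
Reagents that add atoms: none (both partners are numbered reactants)
Why: C-alkylation of the stabilised phosphonate anion installs the homoprenyl group.

**Step 15**
Reactants: 16; 19
Product: 20 (ethyl (2Z,6E)-9-[(2R)-2,8-dimethyl-6-(TIPSO)-2H-chromen-2-yl]-6-methyl-2-(4-methylpent-3-en-1-yl)nona-2,6-dienoate)
Conditions: 19 + NaH (1.1 equiv), THF, −78 °C, 15 min; add 16; −78 → −20 °C
Reagents that add atoms: none (the phosphonate is reactant 19)
Why: the Ando Z-selective Horner–Wadsworth–Emmons reaction with an α-alkyl diaryl phosphonoacetate places CO2Et cis to the chain carbon, giving the required (Z) geometry (about 9:1, E isomer separable).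

**Step 16**
Reactants: 20
Product: 21 (the free acid, still carrying the aryl TIPS ether)
Conditions: LiOH·H2O (10 equiv), THF/MeOH/H2O 3:2:1, 50 °C, 12 h; acidify to pH 4–5 with citric acid
Reagents that add atoms: lithium hydroxide, [Li+].[OH-]
Why: saponification of the ethyl ester; the aryl TIPS ether and all alkenes survive.

**Step 17**
Reactants: 21
Product: 22 ((R)-sargachromenol)
Conditions: TBAF (3 equiv), THF, 0 °C, 30 min; acidify to pH 4–5; work under argon
Reagents that add atoms: none
Why: fluoride cleaves the aryl silyl ether (Si–O cleavage) to release the free phenol.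

## Compound list
1 | 4-methoxy-2-methylphenol | COc1ccc(O)c(C)c1 | starting material
2 | 4-methoxy-2-methylphenyl acetate | COc1ccc(OC(C)=O)c(C)c1 | intermediate
3 | 1-(2-hydroxy-5-methoxy-3-methylphenyl)ethanone | CC(=O)c1cc(OC)cc(C)c1O | intermediate
4 | 1-(2-hydroxy-5-methoxy-3-methylphenyl)butane-1,3-dione | CC(=O)CC(=O)c1cc(OC)cc(C)c1O | intermediate
5 | 6-methoxy-2,8-dimethylchromone | CC1=CC(=O)c2cc(OC)cc(C)c2O1 | intermediate
6 | 6-hydroxy-2,8-dimethylchromone | CC1=CC(=O)c2cc(O)cc(C)c2O1 | intermediate
7 | 2,8-dimethyl-6-(TIPSO)chromone | CC1=CC(=O)c2cc(O[Si](C(C)C)(C(C)C)C(C)C)cc(C)c2O1 | intermediate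
8 | [2-(1,3-dioxolan-2-yl)ethyl]magnesium bromide | Br[Mg]CCC1OCCO1 | starting material
9 | (R)-2-[2-(1,3-dioxolan-2-yl)ethyl]-2,8-dimethyl-6-(TIPSO)chroman-4-one | O1CCOC1CC[C@]2(C)CC(=O)c3cc(O[Si](C(C)C)(C(C)C)C(C)C)cc(C)c3O2 | intermediate
10 | corresponding (2R)-chroman-4-ol (C4 epimers; C2 shown) | O1CCOC1CC[C@]2(C)CC(O)c3cc(O[Si](C(C)C)(C(C)C)C(C)C)cc(C)c3O2 | intermediate
11 | (R)-2-[2-(1,3-dioxolan-2-yl)ethyl]-2,8-dimethyl-6-(TIPSO)-2H-chromene | O1CCOC1CC[C@]2(C)C=Cc3cc(O[Si](C(C)C)(C(C)C)C(C)C)cc(C)c3O2 | intermediate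
12 | (R)-3-[2,8-dimethyl-6-(TIPSO)-2H-chromen-2-yl]propanal | O=CCC[C@]1(C)C=Cc2cc(O[Si](C(C)C)(C(C)C)C(C)C)cc(C)c2O1 | intermediate
13 | isopropenylmagnesium bromide | Br[Mg]C(C)=C | starting material
14 | 5-[(2R)-chromen-2-yl]-2-methylpent-1-en-3-ol (carbinol epimers) | C=C(C)C(O)CC[C@]1(C)C=Cc2cc(O[Si](C(C)C)(C(C)C)C(C)C)cc(C)c2O1 | intermediate
15 | ethyl (E)-7-[(2R)-chromen-2-yl]-4-methylhept-4-enoate | CCOC(=O)CC/C(C)=C/CC[C@]1(C)C=Cc2cc(O[Si](C(C)C)(C(C)C)C(C)C)cc(C)c2O1 | intermediate
16 | (E)-7-[(2R)-chromen-2-yl]-4-methylhept-4-enal | O=CCC/C(C)=C/CC[C@]1(C)C=Cc2cc(O[Si](C(C)C)(C(C)C)C(C)C)cc(C)c2O1 | intermediate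
17 | ethyl bis(2-methylphenoxy)phosphorylacetate | CCOC(=O)CP(=O)(Oc1ccccc1C)Oc1ccccc1C | starting material
18 | 5-bromo-2-methylpent-2-ene | CC(C)=CCCBr | starting material
19 | ethyl 2-[bis(2-methylphenoxy)phosphoryl]-6-methylhept-5-enoate | CCOC(=O)C(CCC=C(C)C)P(=O)(Oc1ccccc1C)Oc1ccccc1C | intermediate (reagent)
20 | ethyl (2Z,6E)-9-[(2R)-chromen-2-yl]-6-methyl-2-(4-methylpent-3-enyl)nona-2,6-dienoate | CC(C)=CCC/C(=C/CC/C(C)=C/CC[C@]1(C)C=Cc2cc(O[Si](C(C)C)(C(C)C)C(C)C)cc(C)c2O1)C(=O)OCC | intermediate
21 | the corresponding carboxylic acid (aryl-OTIPS) | CC(C)=CCC/C(=C/CC/C(C)=C/CC[C@]1(C)C=Cc2cc(O[Si](C(C)C)(C(C)C)C(C)C)cc(C)c2O1)C(=O)O | intermediate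
22 | (R)-sargachromenol | CC(C)=CCC/C(=C/CC/C(C)=C/CC[C@]1(C)C=Cc2cc(O)cc(C)c2O1)C(=O)O | target

## Totals
Total steps: 17 (16 on the main line plus 1 reagent-preparation step).
Longest linear sequence: 16 steps (1 → 22, excluding Step 14).

## Three steps most likely to fail
1. **Step 7 (proposed new step: Cu/Josiphos asymmetric addition to 2-methylchromone).** The risks are low reactivity of the vinylogous ester, competing 1,2-addition, and modest ee.
   Fallback (known chemistry): run Step 7 racemic (CuI/TMSCl, achiral phosphine). Resolve chromanone 9 by preparative chiral-phase SFC/HPLC on an amylose column, then assign (R) by optical rotation or a crystalline derivative.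
2. **Step 15 (Ando Z-HWE).** Z/E selectivity may be poor for an α-long-chain phosphonate and an aliphatic aldehyde.
   Fallback: drop the HWE. Add CH2=C(CH2OTBS)MgBr (from 2-bromoallyl TBS ether) to aldehyde 16, then a second Johnson–Claisen (chair transition state fixes the geometry with the CH2OR branch cis to the chain). Follow with DIBAL, Wittig with Ph3P=CMe2, TBS removal (PPTS/MeOH), MnO2, Pinnick oxidation and TBAF.
3. **Step 12 (Johnson–Claisen at 140 °C with acid, on the acid-sensitive tertiary allylic aryl ether).** The risks are C2–O ionisation with racemisation, and E/Z erosion.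
   Fallback: reorder the sequence. Carry the C4-OTBS chromane (no allylic C2–O ether) through Steps 11–16. Then install the chromene late by TBAF followed by Martin-sulfurane dehydration, and finish with saponification.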